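**Retrosynthetic overview**
- Leoligin ⇒ open the ring C2–O bond: the free hydroxyl of acyclic mono-angelate 16 closes onto its own δ-benzylic C–H in the last step, which also sets C2.
- 16 ⇒ angelic acid + the C2-symmetric (2R,3R)-2,3-bis(3,4-dimethoxybenzyl)butane-1,4-diol 13, whose hydroxyls are homotopic, so no protecting group is needed.
- 13 ⇒ LiAlH4 opening of trans-(3R,4R)-dibenzyl lactone 12 ⇒ anti-benzylation of (4R)-lactone 9 with 3,4-dimethoxybenzyl bromide (sets the second centre).
- 9 ⇒ Evans alkylation of the 3-(3,4-dimethoxyphenyl)propanoyl oxazolidinone 4 with tert-butyl bromoacetate (sets the first centre), then reductive auxiliary removal and lactonisation.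
- Ring order: a temporary butyrolactone is made and opened again; the tetrahydrofuran, the only ring of the target, is formed last.

Assumption: the SMILES is read as (2S,3R,4R) on the ring (2,3-trans, 3,4-cis) with a Z (angelate) ester; 3,4-dimethoxybenzyl bromide is bought and used fresh; potentials are against Ag/AgCl.

**Route**

Step 1
Reactants: 1 3-(3,4-dimethoxyphenyl)propanoic acid; 2 (4S)-4-isopropyloxazolidin-2-one
Product: 4 (4S)-3-[3-(3,4-dimethoxyphenyl)propanoyl]-4-isopropyloxazolidin-2-one, via mixed pivalic anhydride 3 (not isolated)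
Conditions: PivCl, Et3N, THF, −20 to 0 °C; then LiCl, 2, 0 °C to rt
Reagents that add atoms: none
Why: N-acylation of an oxazolidinone through a mixed pivalic anhydride (LiCl/Et3N activation), in which the nucleophile attacks the unhindered arylpropanoyl carbonyl; no stereocentre is formed or touched.

Step 2
Reactants: 4 (4S)-3-[3-(3,4-dimethoxyphenyl)propanoyl]-4-isopropyloxazolidin-2-one; 5 tert-butyl bromoacetate
Product: 7 tert-butyl (3R)-3-(3,4-dimethoxybenzyl)-4-[(4S)-4-isopropyl-2-oxooxazolidin-3-yl]-4-oxobutanoate, via sodium Z-enolate 6 (not isolated)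
Conditions: NaN(SiMe3)2 (1.1 equiv), THF, −78 °C, 45 min; then 5 (1.5 equiv), −78 to −40 °C
Reagents that add atoms: none
Why: Evans asymmetric alkylation, in which the chelated sodium Z-enolate is alkylated by the reactive bromoacetate on the face anti to the isopropyl group, setting the new centre as R (diastereomer ratio normally above 95:5).

Step 3
Reactants: 7 tert-butyl (3R)-3-(3,4-dimethoxybenzyl)-4-[(4S)-4-isopropyl-2-oxooxazolidin-3-yl]-4-oxobutanoate
Product: 9 (4R)-4-(3,4-dimethoxybenzyl)dihydrofuran-2(3H)-one, via hydroxy ester 8 (not isolated)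
Conditions: LiBH4 (1.5 equiv), MeOH (1.5 equiv), THF, 0 °C; aq NH4Cl work-up; then TsOH·H2O (5 mol%), toluene, 80 °C
Reagents that add atoms: none
Why: Reductive cleavage of the N-acyl oxazolidinone by LiBH4 (hydride attacks the exocyclic imide carbonyl and leaves the tert-butyl ester alone) followed by acid-catalysed lactonisation of the γ-hydroxy ester; the R centre is not enolisable at the imide-derived carbon once reduced and is carried through unchanged, and auxiliary 2 is recovered.

Step 4
Reactants: 9 (4R)-4-(3,4-dimethoxybenzyl)dihydrofuran-2(3H)-one; 10 3,4-dimethoxybenzyl bromide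
Product: 12 (3R,4R)-3,4-bis(3,4-dimethoxybenzyl)dihydrofuran-2(3H)-one, via lithium lactone enolate 11 (not isolated)
Conditions: LiN(SiMe3)2 (1.05 equiv), THF, −78 °C, 1 h; then 10 (1.1 equiv), DMPU (2 equiv), −78 to −30 °C
Reagents that add atoms: none
Why: Diastereoselective alkylation of a β-substituted butyrolactone enolate, in which the benzyl bromide approaches the planar enolate anti to the existing C4 benzyl group, so the new C3 centre is R and the lactone is trans.

Step 5
Reactants: 12 (3R,4R)-3,4-bis(3,4-dimethoxybenzyl)dihydrofuran-2(3H)-one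
Product: 13 (2R,3R)-2,3-bis(3,4-dimethoxybenzyl)butane-1,4-diol
Conditions: LiAlH4 (1.5 equiv), THF, 0 °C to rt
Reagents that add atoms: none
Why: Hydride reduction of a lactone to the diol, in which reduction of the carbonyl is much faster than enolisation, so both R centres are kept and the C2-symmetric diol results.

Step 6
Reactants: 13 (2R,3R)-2,3-bis(3,4-dimethoxybenzyl)butane-1,4-diol; 14 angelic acid = (2Z)-2-methylbut-2-enoic acid
Product: 16 (2R,3R)-4-hydroxy-2,3-bis(3,4-dimethoxybenzyl)butyl (2Z)-2-methylbut-2-enoate, via angelic trichlorobenzoic anhydride 15 (not isolated)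
Conditions: 14 (1 equiv), 2,4,6-trichlorobenzoyl chloride, Et3N, toluene, rt, 2 h; then 13 (3 equiv, excess recovered), 75 °C
Reagents that add atoms: none
Why: Yamaguchi-type mixed-anhydride esterification run hot without DMAP, which keeps the Z (angelate) geometry; the two hydroxyls of C2-symmetric 13 are homotopic, so every monoacylation gives the same compound, and the threefold excess of 13 limits diester formation.

Step 7
Reactants: 16 (2R,3R)-4-hydroxy-2,3-bis(3,4-dimethoxybenzyl)butyl (2Z)-2-methylbut-2-enoate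
Product: 20 leoligin = [(2S,3R,4R)-4-(3,4-dimethoxybenzyl)-2-(3,4-dimethoxyphenyl)oxolan-3-yl]methyl (2Z)-2-methylbut-2-enoate, via alkoxyl radical 17 (not isolated), via benzylic radical 18 (not isolated), via benzylic cation 19 (not isolated)
Conditions: CeCl3 (10 mol%), nBu4NCl (0.5 equiv), 2,4,6-collidine (1 equiv), nBu4NPF6 (0.1 M), MeCN, 400 nm LEDs, undivided cell, graphite-felt anode at +0.7 V vs Ag/AgCl, Pt cathode, 20 °C, 2.2 F/mol
Reagents that add atoms: none
Why: Proposed new method: a cerium-chloride electrophotocatalytic dehydrogenative δ-C–H etherification, in which anodically formed tetravalent cerium binds the free alcohol, 400 nm ligand-to-metal charge transfer releases alkoxyl radical 17 and trivalent cerium, a 1,5-hydrogen-atom transfer through a six-membered transition state moves the radical to the weak, electron-rich benzylic C–H next to the ester-bearing centre (18; the other benzylic CH2 would need a disfavoured 1,4-shift, the δ C–H of the acyloxymethyl group is stronger and electron-poor, and the product has no O–H from which the cycle could restart), a second tetravalent cerium or the anode oxidises this radical to the p-methoxy-stabilised cation 19, and the same hydroxyl closes the five-membered ring with the aryl group anti to the neighbouring angeloyloxymethyl group, setting C2 as S (2,3-trans) while the protons leave as H2 at the cathode; the anode potential lies well below that of the dimethoxyarenes, and the closest known reaction types are the Suárez hypoiodite alkoxyl-radical/1,5-hydrogen-transfer tetrahydrofuran synthesis and the cerium charge-transfer δ-C–H amination of alkanols, neither of which is an iodine-free, catalytic, dehydrogenative ring closure.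

**Compound list**
1 | 3-(3,4-dimethoxyphenyl)propanoic acid | COc1ccc(CCC(=O)O)cc1OC | starting material
2 | (4S)-4-isopropyloxazolidin-2-one | CC(C)[C@H]1COC(=O)N1 | starting material
3 | 3-(3,4-dimethoxyphenyl)propanoic pivalic anhydride | COc1ccc(CCC(=O)OC(=O)C(C)(C)C)cc1OC | intermediate
4 | (4S)-3-[3-(3,4-dimethoxyphenyl)propanoyl]-4-isopropyloxazolidin-2-one | COc1ccc(CCC(=O)N2[C@@H](C(C)C)COC2=O)cc1OC | intermediate
5 | tert-butyl bromoacetate | CC(C)(C)OC(=O)CBr | starting material
6 | sodium (1Z)-3-(3,4-dimethoxyphenyl)-1-[(4S)-4-isopropyl-2-oxooxazolidin-3-yl]prop-1-en-1-olate | COc1ccc(C/C=C(\O[Na])N2[C@@H](C(C)C)COC2=O)cc1OC | intermediate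
7 | tert-butyl (3R)-3-(3,4-dimethoxybenzyl)-4-[(4S)-4-isopropyl-2-oxooxazolidin-3-yl]-4-oxobutanoate | CC(C)(C)OC(=O)C[C@@H](Cc1ccc(OC)c(OC)c1)C(=O)N1[C@@H](C(C)C)COC1=O | intermediate
8 | tert-butyl (3R)-3-(3,4-dimethoxybenzyl)-4-hydroxybutanoate | CC(C)(C)OC(=O)C[C@@H](Cc1ccc(OC)c(OC)c1)CO | intermediate
9 | (4R)-4-(3,4-dimethoxybenzyl)dihydrofuran-2(3H)-one | O=C1C[C@@H](Cc2ccc(OC)c(OC)c2)CO1 | intermediate
10 | 3,4-dimethoxybenzyl bromide | COc1ccc(CBr)cc1OC | starting material
11 | lithium (4R)-4-(3,4-dimethoxybenzyl)-4,5-dihydrofuran-2-olate | [Li]OC1=C[C@@H](Cc2ccc(OC)c(OC)c2)CO1 | intermediate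
12 | (3R,4R)-3,4-bis(3,4-dimethoxybenzyl)dihydrofuran-2(3H)-one | O=C1[C@H](Cc2ccc(OC)c(OC)c2)[C@@H](Cc2ccc(OC)c(OC)c2)CO1 | intermediate
13 | (2R,3R)-2,3-bis(3,4-dimethoxybenzyl)butane-1,4-diol | OC[C@H](Cc1ccc(OC)c(OC)c1)[C@@H](Cc1ccc(OC)c(OC)c1)CO | intermediate
14 | angelic acid, (2Z)-2-methylbut-2-enoic acid | C/C=C(/C)C(=O)O | starting material
15 | (2Z)-2-methylbut-2-enoic 2,4,6-trichlorobenzoic anhydride | C/C=C(/C)C(=O)OC(=O)c1c(Cl)cc(Cl)cc1Cl | intermediate
16 | (2R,3R)-4-hydroxy-2,3-bis(3,4-dimethoxybenzyl)butyl (2Z)-2-methylbut-2-enoate | C/C=C(/C)C(=O)OC[C@H](Cc1ccc(OC)c(OC)c1)[C@@H](Cc1ccc(OC)c(OC)c1)CO | intermediate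
17 | alkoxyl (O-centred) radical of 16 | C/C=C(/C)C(=O)OC[C@H](Cc1ccc(OC)c(OC)c1)[C@@H](Cc1ccc(OC)c(OC)c1)C[O] | intermediate
18 | benzylic radical of 16, at the ArCH2 carbon on the centre that bears the angeloyloxymethyl group | C/C=C(/C)C(=O)OC[C@H]([CH]c1ccc(OC)c(OC)c1)[C@@H](Cc1ccc(OC)c(OC)c1)CO | intermediate
19 | benzylic cation at the same carbon | C/C=C(/C)C(=O)OC[C@H]([CH+]c1ccc(OC)c(OC)c1)[C@@H](Cc1ccc(OC)c(OC)c1)CO | intermediate
20 | leoligin, [(2S,3R,4R)-4-(3,4-dimethoxybenzyl)-2-(3,4-dimethoxyphenyl)oxolan-3-yl]methyl (2Z)-2-methylbut-2-enoate | C/C=C(/C)C(=O)OC[C@H]1[C@@H](Cc2ccc(OC)c(OC)c2)CO[C@@H]1c1ccc(OC)c(OC)c1 | target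

**Totals**
Total step count: 7. Longest linear sequence: 7 steps (1 → 4 → 7 → 9 → 12 → 13 → 16 → 20).

**Three steps most likely to fail**

Step 7 (the proposed ring closure). The risks are:
- chlorine-atom chemistry from the cerium chloride complex once the alcohol is consumed;
- loss of formaldehyde from radical 17 by β-scission;
- some 1,5-hydrogen transfer from the acyloxymethyl CH2 instead of the benzylic CH2;
- capture of cation 19 by the second arene to give an aryltetralin;
- partial Z-to-E isomerisation of the angelate;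
- a modest trans:cis ratio at C2.

The fallback uses known chemistry, sets out from lactone 9 and comes back at target 20. The benzylic oxygen is brought in by an aldol reaction instead of a C–H oxidation.
- Lithium enolate 11 (made as in step 4) adds to 3,4-dimethoxybenzaldehyde in THF at −78 °C, anti to the C4 benzyl group, to give (3S,4R)-4-(3,4-dimethoxybenzyl)-3-[(3,4-dimethoxyphenyl)(hydroxy)methyl]dihydrofuran-2(3H)-one F1 as a mixture of carbinol epimers.
- LiAlH4 in THF reduces F1 to (2R,3R)-2-(3,4-dimethoxybenzyl)-3-[(3,4-dimethoxyphenyl)(hydroxy)methyl]butane-1,4-diol F2.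
- Catalytic camphorsulfonic acid in CH2Cl2 at 0 °C ionises the benzylic alcohol of F2. Only the hydroxymethyl group on the benzyl-bearing carbon can close a five-membered ring, so both carbinol epimers converge on the 2,3-trans product [(2S,3R,4R)-4-(3,4-dimethoxybenzyl)-2-(3,4-dimethoxyphenyl)oxolan-3-yl]methanol F3.
- Mitsunobu esterification of F3 with angelic acid 14 (PPh3, DIAD, THF, 0 °C), which activates the alcohol and so leaves the Z geometry alone, gives 20.

Step 4 (lactone benzylation). The electron-rich benzyl bromide is unstable, double alkylation can compete, and any cis lactone must be removed. The fallback sets out from imide 4 and comes back at diol 13, making the central bond between the two stereocentres instead of the bond to the benzyl group.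
- LiN(iPr)2 in THF at −78 °C gives lithium (1Z)-3-(3,4-dimethoxyphenyl)-1-[(4S)-4-isopropyl-2-oxooxazolidin-3-yl]prop-1-en-1-olate F4.
- TiCl4 (one-electron oxidant, −78 °C to rt) couples two molecules of F4 through the faces anti to the isopropyl groups to give (4S,4'S)-3,3'-[(2R,3R)-2,3-bis(3,4-dimethoxybenzyl)butanedioyl]bis(4-isopropyloxazolidin-2-one) F5, purified by crystallisation from the minor R,S isomer.
- LiBH4 (H2O, Et2O/THF, 0 °C to rt) removes both auxiliaries from F5 and gives 13.

Step 6 (mono-angeloylation). The selectivity is only statistical, the mono- and diesters must be separated from the recovered diol, and the hot mixed-anhydride conditions may give some tiglate. The fallback sets out from 13 and comes back at 16, replacing statistics by a protecting group.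
- One equivalent of NaH in THF gives the sparingly soluble sodium (2R,3R)-4-hydroxy-2,3-bis(3,4-dimethoxybenzyl)butan-1-olate F6, which TBSCl converts into (2R,3R)-4-[(tert-butyldimethylsilyl)oxy]-2,3-bis(3,4-dimethoxybenzyl)butan-1-ol F7.
- With the second hydroxyl blocked, F7 is esterified with angelic acid 14 under Mitsunobu conditions (PPh3, DIAD, THF, 0 °C) to give (2R,3R)-4-[(tert-butyldimethylsilyl)oxy]-2,3-bis(3,4-dimethoxybenzyl)butyl (2Z)-2-methylbut-2-enoate F8.
- HF·pyridine in THF removes the silyl group from F8 and returns 16.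

**Further compounds**
F1 | step 7 | (3S,4R)-4-(3,4-dimethoxybenzyl)-3-[(3,4-dimethoxyphenyl)(hydroxy)methyl]dihydrofuran-2(3H)-one, both carbinol epimers | O=C1[C@H](C(O)c2ccc(OC)c(OC)c2)[C@@H](Cc2ccc(OC)c(OC)c2)CO1
F2 | step 7 | (2R,3R)-2-(3,4-dimethoxybenzyl)-3-[(3,4-dimethoxyphenyl)(hydroxy)methyl]butane-1,4-diol, both carbinol epimers | OC[C@H](C(O)c1ccc(OC)c(OC)c1)[C@@H](Cc1ccc(OC)c(OC)c1)CO
F3 | step 7 | [(2S,3R,4R)-4-(3,4-dimethoxybenzyl)-2-(3,4-dimethoxyphenyl)oxolan-3-yl]methanol | OC[C@H]1[C@@H](Cc2ccc(OC)c(OC)c2)CO[C@@H]1c1ccc(OC)c(OC)c1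
F4 | step 4 | lithium (1Z)-3-(3,4-dimethoxyphenyl)-1-[(4S)-4-isopropyl-2-oxooxazolidin-3-yl]prop-1-en-1-olate | COc1ccc(C/C=C(\O[Li])N2[C@@H](C(C)C)COC2=O)cc1OC
F5 | step 4 | (4S,4'S)-3,3'-[(2R,3R)-2,3-bis(3,4-dimethoxybenzyl)butanedioyl]bis(4-isopropyloxazolidin-2-one) | O=C(N1[C@@H](C(C)C)COC1=O)[C@H](Cc1ccc(OC)c(OC)c1)[C@@H](Cc1ccc(OC)c(OC)c1)C(=O)N1[C@@H](C(C)C)COC1=O
F6 | step 6 | sodium (2R,3R)-4-hydroxy-2,3-bis(3,4-dimethoxybenzyl)butan-1-olate | [Na]OC[C@H](Cc1ccc(OC)c(OC)c1)[C@@H](Cc1ccc(OC)c(OC)c1)CO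
F7 | step 6 | (2R,3R)-4-[(tert-butyldimethylsilyl)oxy]-2,3-bis(3,4-dimethoxybenzyl)butan-1-ol | CC(C)(C)[Si](C)(C)OC[C@H](Cc1ccc(OC)c(OC)c1)[C@@H](Cc1ccc(OC)c(OC)c1)CO
F8 | step 6 | (2R,3R)-4-[(tert-butyldimethylsilyl)oxy]-2,3-bis(3,4-dimethoxybenzyl)butyl (2Z)-2-methylbut-2-enoate | C/C=C(/C)C(=O)OC[C@H](Cc1ccc(OC)c(OC)c1)[C@@H](Cc1ccc(OC)c(OC)c1)CO[Si](C)(C)C(C)(C)C
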